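The earlier runs and the new flask come from a simulation with made-up constants.

| flask | starting material | protic impurity | temperature | remark | time |
|---|---|---|---|---|---|
| summer | 3.4 mM | 1.5 mM | 75 °C | run made earlier |  |
| dusk | 7.5 mM | 1.5 mM | 100 °C | run made earlier |  |
| winter | 5 mM | 3 mM | 75 °C | run made earlier |  |
| south-east | 5.0 mM | 1.50 mM | 120 °C |  | 2.5 min |
| north | 5.0 mM | 1.50 mM | 80 °C |  | 10 min |

- summer (time / min: product / %, starting material / %): 0.833: 2.3, 26.5; 1.33: 5.4, 14.1; 2.00: 11.0, 5.3; 4.00: 30.9, 0; 6.00: 44.0, 0; 10.0: 57.5, 0.3
- dusk (time / min: product / %, starting material / %): 0.250: 14.6, 4.2; 0.667: 50.1, 0.5; 1.33: 75.5, 0.9; 2.00: 81.5, 1.2; 3.00: 83.1, 0.3; 4.00: 84.5, 0.2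
- winter (time / min: product / %, starting material / %): 2.00: 8.8, 3.3; 4.00: 23.8, 0.1; 6.00: 33.6, 0.4; 8.00: 40.5, 0; 10.0: 44.5, 0

(each reading ± 0.5 percentage points)

- in percentages every species weighs as the starting material in it: one homo dimer counts as two
- on the list of suspects stand: starting material -> intermediate A; intermediate A <-> intermediate B; intermediate A -> intermediate C; intermediate C -> product; 2 starting material -> homo dimer; starting material + protic impurity -> quenched substrate

* the flask that ends with the higher amount of product, in percent of the starting material charged, or "neither" when 2 percentage points or less lies between them (south-east / north / neither)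
* final product, as a percentage of the starting material charged, in south-east
* final product, as a percentage of the starting material charged, in north

Look first at what is left of the protic impurity when a flask has finished, since the leftover records a race. Starting material can leave by a first-order route to intermediate A, which leads on to product, or by a second-order route with the impurity to quenched substrate. Dividing the two rate laws and integrating until the starting material is gone gives: charged [starting material] minus impurity consumed equals L times ln(charged [protic impurity] / final [protic impurity]).

In the winter run, the last product gaps, 6.9 percentage points and then 4 points, shrink with a time constant of 3.67 min and point to a plateau near 50.0%. So my estimate is that winter consumed 2.50 mM of impurity, and L reads 1.40 mM. This L is the break-even level, the [protic impurity] at which both routes carry equal flow: a selectivity factor with a unit. The dusk run, taking its last reading as plateau, reads 4.25 mM, and its tail gives a time constant of 0.610 min.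

Winter has north's charge of starting material, but north has an 80 °C bath and winter has twice the impurity. Straight lines in ln against reciprocal temperature put L at 1.77 mM for north, so north is charged below break-even, whereas winter is charged above it. Solving the balance by repeated substitution, north leaves 0.187 mM of impurity, which caps product at 73.7%. Its time constant of 2.51 min fits 3.98 times into the run, so I expect 72.4%. For south-east the same lines put L at 9.34 mM, the balance leaves 0.934 mM of impurity, and I expect 88.7%.

The forecast names south-east, with 89% against 71%, holding that “heat favours activation”.

The simulation gives south-east: 86.1% in south-east and 71.6% in north.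

    starting material → intermediate A (k = 0.0281 s⁻¹, Ea = 104 kJ mol⁻¹)
    intermediate A ⇌ intermediate B (K = 0.600, k = 0.0223 s⁻¹, Ea = 92.0 kJ mol⁻¹, ΔH = 0 kJ mol⁻¹)
    intermediate A → intermediate C (k = 0.0467 s⁻¹, Ea = 89.0 kJ mol⁻¹)
    intermediate C → product (k = 0.00692 s⁻¹, Ea = 89.0 kJ mol⁻¹)
    2 starting material → homo dimer (k = 0.00810 M⁻¹ s⁻¹, Ea = 81.0 kJ mol⁻¹)
    starting material + protic impurity → quenched substrate (k = 16.1 M⁻¹ s⁻¹, Ea = 64.0 kJ mol⁻¹)
    (constants at 80 °C)

In south-east the midpoint of the activation turnover came at 0.587 s, and by 1.25 min product stood at 86.1% beside 13.8% quenched substrate. South-east's leftover, 54.0% of the impurity's charge, puts L at 6.98 mM, not 9.34 mM. For the same charge at 95 °C, the two runs give L as 3.44 mM and a quenched share of 20.5%. That neighbouring flask ended with 21.7% quenched substrate.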